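If you repeat this run, watch how the rate answers a charge, not just the rate itself.

| setting | amber | teal | flask |
|---|---|---|---|
| left-handed substrate | 0.10 M | 0.40 M | 0.20 M |
| right-handed substrate | 0.10 M | 0.40 M | 0.20 M |
| partner | 0.24 M | 0.24 M | 0.240 M |
| free catalyst | 0.42 mM | 0.42 mM | 0.42 mM |
| added ligand | 0.27 mM | 0.27 mM | 0.27 mM |
| remark | run made earlier | run made earlier |  |

- amber (time / min: left-handed product / %, left-handed substrate / %): 4.00: 4.2, 46.1; 12.0: 10.3, 39.7; 20.0: 14.5, 34.9; 30.0: 20.0, 29.5; 50.0: 25.9, 23.2
- teal (time / min: left-handed product / %, left-handed substrate / %): 10.0: 5.8, 44.2; 20.0: 9.2, 40.3; 30.0: 12.3, 36.5; 40.0: 13.8, 34.9; 50.0: 16.0, 33.7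

(standard deviation of a reading: 0.5 percentage points)

- apparent order in free catalyst when 30 % of the left-handed substrate and right-handed substrate together are converted (percent change of the rate of making left-handed product for one percent more free catalyst charged)

- free catalyst is single-handed; left-handed substrate and right-handed substrate are mirror images of each other, charged as a racemate, each of them at the stated concentration
- the earlier runs were read with a standard deviation of 0.5 percentage points
- no earlier run changes the charge of free catalyst; that part of a forecast is a guess

Work in logarithms. Amber reaches 4.2 % left-handed product at its first reading, and teal reaches 5.8 %. Those shares differ by 1.6 percentage points, so the comparison is rough. The mean rates up to there are 0.00210 M min⁻¹ for amber and 0.00464 M min⁻¹ for teal. From them I read 0.572, with readings that scatter by 0.5 points. This is the log slope: the logarithm of a rate factor over the logarithm of the charge factor. It is below one, so the early rate grows less than in proportion to the substrate charge.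

Your flask has c(left-handed substrate) = 0.20 M, twice amber's. The log slope therefore gives 1.49 times amber's early rate. Keep that charge, and keep c(partner) and the added ligand as they stand. Neither earlier run changes c(free catalyst), so that is the charge to change next. My guess for its log slope is one.

The forecast says 2.3, with a range from 1.2 to 3, and it warns: “The runs never varied the catalyst, so the rest is a guess.” My guess is lower.

The flask gives 0.85 at 30 % conversion, above the 0.572 read for the substrate from the early readings of amber and teal.

    free catalyst + left-handed substrate ⇌ catalyst intermediate A (K = 3.50 M⁻¹, k = 130 M⁻¹ s⁻¹)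
    2 free catalyst ⇌ resting dimer (K = 3400 M⁻¹, k = 1.80 M⁻¹ s⁻¹)
    free catalyst + added ligand ⇌ idle complex, settled at all times (K = 3400 M⁻¹)
    partner + catalyst intermediate A → free catalyst + left-handed product (k = 2.20 M⁻¹ s⁻¹)
    free catalyst + right-handed substrate ⇌ catalyst intermediate B (K = 1.30 M⁻¹, k = 67.0 M⁻¹ s⁻¹)
    partner + catalyst intermediate B → free catalyst + right-handed product (k = 0.760 M⁻¹ s⁻¹)

On a further run of this flask with twice the partner, the rate factor 3.26 gives a log slope of 1.70, also above 0.572. In this flask at 23.1 min, catalyst intermediate A falls back 96 times faster than it goes on to left-handed product. At 80.0 min, its net making over its net use stands at 1.00, with 10.0 % of the catalyst charged in it.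

(The data are simulated with made-up constants; noise was put on by code.)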